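A ratio told me most about these flasks, in which substrate and coupling partner make target under a catalyst: in the winter run, the mean rate up to 9.2 min, 0.0199 M/min, over the mean rate up to 1.1 min, 0.0518 M/min, is 38.4%. I called this ratio, late mean rate over early mean rate, the kept share.

| flask | substrate | coupling partner | catalyst | time |
|---|---|---|---|---|
| winter | 0.800 M | 1.20 M | 0.0160 M |  |
| autumn | 0.400 M | 0.800 M | 0.0160 M |  |
| spring | 0.800 M | 1.20 M | 0.0320 M |  |
| dawn | 0.260 M | 1.20 M | 0.00530 M | 9.2 min |

| run | time / min | [target] / M |
|---|---|---|
| winter run | 0.37 | 0.020 |
| winter run | 0.63 | 0.038 |
| winter run | 1.1 | 0.057 |
| winter run | 1.8 | 0.079 |
| winter run | 3.1 | 0.121 |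
| winter run | 5.4 | 0.168 |
| winter run | 9.2 | 0.183 |
| autumn run | 0.37 | 0.012 |
| autumn run | 0.63 | 0.009 |
| autumn run | 1.1 | 0.015 |
| autumn run | 1.8 | 0.040 |
| autumn run | 3.1 | 0.045 |
| autumn run | 5.4 | 0.072 |
| autumn run | 9.2 | 0.086 |
| spring run | 0.37 | 0.046 |
| spring run | 0.63 | 0.064 |
| spring run | 1.1 | 0.101 |
| spring run | 1.8 | 0.151 |
| spring run | 3.1 | 0.206 |
| spring run | 5.4 | 0.263 |
| spring run | 9.2 | 0.278 |

(readings scatter by 0.004 M)

1. the power of [catalyst] that the first rate follows, about the charge of the winter run; measure it at two percent of substrate made into target
2. target in the dawn run at 9.2 min, as a share of the substrate charged
3. which of these the readings show (the product reacts on with the second partner / nothing beyond the main steps / the catalyst dies by itself / the catalyst rests as a dimer / the product binds the second partner)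

- Overall: substrate + coupling partner -> target, with catalyst as catalyst.
- Constant volume, constant temperature.
- A reading of a species includes what of it is bound.
- "The second partner" is coupling partner.
- An order is taken over about fifteen percent of the charge, up and down.

Doubling the catalyst from the winter run to the spring run took the reading at 1.1 min from 0.057 M to 0.101 M, twice the winter value, which reads from this one pair as an order in [catalyst] of 0.825, and I committed to an order of one. The autumn reading of 0.045 M at 3.1 min is a third of the winter one, and the autumn substrate and partner charges multiply to a third of winter's, so I took the rate as first order in each, although the autumn run changes both together.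

The kept share is 32.9% in the spring run, less than in the winter run, and 68.6% in the autumn run, more than in the winter run, though the autumn share leans on a small reading of 0.015 M with a scatter of 0.004 M. A catalyst decaying on its own clock should leave these shares close together. Their spread suggested instead a loss that starts at zero and grows against the making rate as target builds up, and that weakens with less partner: target reacting on with coupling partner.

For the dawn run, the winter early rate scaled by substrate and catalyst is 0.00558 M/min. One extreme, with nothing lost, gives 19.7% of its substrate by 9.2 min; the other, a miniature of the winter run, keeps 38.4% of that, or 7.56%. The dawn run has a third of the winter catalyst and the same partner charge, and the spring run kept less than the winter run with more catalyst, so I placed the dawn run between these two estimates, which are not bounds. Carrying the line through the spring and winter shares down to the dawn catalyst gave me a kept share of 42.0%, hence 8.27%.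

The forecast gave an order of 0.95, 9.5% and the catalyst dies by itself, in its words “So the catalyst dies”.

The flask gave an order of 1.0, 10.7% and the product reacts on with the second partner.

    catalyst + substrate ⇌ catalyst-substrate complex, settled at all times (0.2040 /M)
    catalyst-substrate complex + coupling partner → target + catalyst + by-product (21.42 /M/min)
    target + coupling partner → side product (0.1386 /M/min)

The dawn run's kept share, reckoned on my scaled early rate, came to 54.1%, above my 42.0%. Taking away the step from target and coupling partner to side product lifts the dawn run from 10.7% to 21.2%, so that step costs about half of the target.

All runs come from a simulation with constants of no real substance, noise included.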